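## Structural features

The target is a linear hexaaryl pentaether: six benzene rings (A to F, from the 2,4,6-trihydroxyphenyl end to the 3,4,5-trihydroxyphenyl end) joined only by five C–O–C bridges and carrying fifteen free phenolic hydroxyls. It has no stereocentre and no other element of chirality, so nothing stereochemical has to be set or preserved. Each bridging oxygen is bonded on one side to a carbon with two oxygenated ortho neighbours (ring A C1, ring B C4, ring C C6, ring D C4, ring E C4) and on the other side to a less hindered carbon (ring B C1, ring C C1, ring D C1, ring E C1, ring F C1), so every diaryl ether is hindered and electron-rich. The fragile part is the free polyphenol: the 1,2,3-triol arrays of rings C and F and the phloroglucinol-type ring A oxidise easily in air, above all under base, and all six rings are strongly nucleophilic. The real difficulty is ring C, which is oxygenated on five contiguous carbons (C1 ether to ring B, C6 ether to ring D, hydroxyls at C3, C4 and C5) with a single C2–H, and for which no simple building block with the two neighbouring ether positions differentiated exists. The key step exploits exactly this array: C1, C6, C5 and C4 with their oxygens come from the four carbons of a squarate, and C3 with its oxygen plus C2–H come from an alpha-oxygenated vinyl unit, so that the most congested ether (ring C C6 to ring D) already exists as an aryloxy squarate before ring C is formed.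

## Logic of the disconnections

27 to 26: the fifteen O–alkyl bonds (fourteen O–CH3, one O–C2H5) are cut. The free polyphenol cannot be carried through copper chemistry, so all hydroxyls travel as simple alkyl ethers that one Lewis-acid operation removes. The forward step must cleave every alkyl ether without touching the five diaryl ether bonds, and the product must be isolated without air.

26 to 22 and 25: the bond between the ring D C4 oxygen and ring E C1 is cut. The oxygen stays on the hindered carbon as a phenol nucleophile and the unhindered ring E carbon becomes the electrophile. This splits the hexamer into a tetramer and a dimer. The forward step must arylate a phenol lying between two methoxy groups with an electron-rich bromide.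

25 to 23 and 24: the bond between the ring E C4 oxygen and ring F C1 is cut, by the same polarity argument. Both pieces are catalogue compounds. The forward coupling must leave the C–Br bond of 23 intact, which calls for an oxidative copper coupling at room temperature.

22 to 21: the O–benzyl bond on ring D C4 is cut. Benzyl is the one ether removable by hydrogenolysis while every methyl and ethyl ether stays, so ring D C4 can be unveiled alone. No aryl halide may remain in the molecule at that stage.

21 to 15 and 20: the bond between the ring C C1 oxygen and ring B C4 is cut. The oxygen must be on ring C here, because the ring-forming step delivers C1 as a free hydroxyl; the electrophile is therefore the iodide between two methoxy groups. Two dimers of similar size result. The forward step is a copper coupling with a doubly ortho-substituted iodide, the hardest coupling of the route.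

20 to 18 and 19, and 18 to 16: the bond between the ring A C1 oxygen and ring B C1 is cut, then the C–B bond of 18 is traced to a C–H bond of 16. The oxygen sits on the hindered ring A carbon as a phenol and ring B C1 is the unhindered boron partner, with the iodide for the next coupling already in place. The forward steps need C–H borylation at the one unhindered position of 16 and an oxidative coupling mild enough to spare the C–I bond.

15 to 12 (key disconnection): the C1–C2 bond of ring C is cut and C1 is reconnected to C4, which turns the pentaoxygenated benzene into a cyclobutenone carrying a 1-alkoxyvinyl group. Four of the five oxygens are then already on the four-membered ring and the fifth is on the vinyl group. The forward step needs the vinyl group to rotate inward on ring opening, and the C4 oxygen must be capped so that C1 is the only free hydroxyl in 15.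

12 to 8 and 9: the C4–C(vinyl) bond and the O–CH3 bond of the tertiary ether are cut. This leaves a squarate bearing ring D and a two-carbon vinyl ether. The forward addition must choose the carbonyl next to the methoxy-bearing carbon, and the alkoxide must be capped cold before it ring-opens.

8 to 6 and 4, and 6 to 5: the two vinylogous ester C–O bonds are cut back to the dichloride and then to the diacid. Chloride displacement is irreversible, whereas direct aryloxy-for-alkoxy exchange on a dialkyl squarate is not. The forward step must substitute the two chlorides one after the other by two different oxygen nucleophiles.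

4 to 2 to 1: the ring D C1–O bond is traced to a formyl group and the benzyl ether to a free phenol. The starting aldehyde carries ring D's full oxygen pattern. The forward oxidation needs the aryl group to migrate, which the para oxygen secures.

## Other disconnections considered

Alternative 1: The cut is at three C(aryl)–OH bonds, at ring A C4, ring C C4 and ring F C4, each traced back to a formyl group in the hexaaryl ether trialdehyde A2. On ring A the hydroxyl concerned is the one para to the ether oxygen, which is C4 in the numbering used here, because C1 carries the bridge to ring B. In the forward key step a peracid would add to each formyl group, the aryl group would migrate to oxygen (Baeyer–Villiger/Dakin), and hydrolysis of the three formates would give the triol A1.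
- In favour: a formyl group para to a fluoride opens that carbon to SNAr, so the ethers at ring A C1, ring C C1 and ring F C1 could be made from phenoxides without copper. The oxidation is the same reaction type as step 2 of the chosen route and is dependable for rings with a para oxygen.
- Against: the step forms no ring and no skeletal bond, so ring C with its five contiguous oxygens must still be assembled by other means. The ether at ring C C6 is meta to the formyl group and not activated, and the ring D–ring E ether has no formyl handle. Three oxidations must go to completion on a molecule with six electron-rich rings that a peracid can also hydroxylate.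
- Comparison: on structure it supplies three easy oxygens where the chosen plan creates ring C whole. On mechanism it needs three intermolecular oxidations with a chemoselectivity question, against one reagent-free unimolecular cascade. On step economy it needs at least as many ether-forming steps plus a purpose-made ring C fluoroaldehyde. It is the equal of the chosen plan in the end game (one global demethylation, of twelve ethers instead of fifteen) and the better in avoiding copper for three of the five ether bonds.

Alternative 2: The cut is at ring F's C2–C3 and C1–C6 bonds, back to the aryl ethynyl ether A4 (ring E already on the oxygen) and the cyclobutenone A5. In the forward key step heating would open A5 to a vinylketene, which would add [2+2] to the electron-rich alkyne of A4; the vinylcyclobutenone adduct would reopen and close by 6π electrocyclisation (Danheiser benzannulation) to the phenol A3.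
- In favour: the ring E C4–O–ring F ether, on a carbon between two methoxy groups, would be made without any coupling. The regiochemistry is inherent, since the alkyne oxygen ends meta to the new hydroxyl.
- Against: ring F is the simplest ring of the target and can be bought as 24, so a ring synthesis gains little. A4 and A5 each need several steps and both are sensitive. After debenzylation of A3 the ring E C1 oxygen sits on the unhindered carbon, so the bond to ring D would need ring D C4, between two methoxy groups, as electrophile, which is the mismatched polarity. Ring C remains unsolved.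
- Comparison: on structure it spends a ring construction on the easiest ring. On mechanism it belongs to the same family (4π opening, 6π closure) and is equal in regiochemical reliability, but it is bimolecular and competes with ketene dimerisation. On step economy it needs at least five steps for what step 11 does in one. It is the better in forming two C–C bonds in one step, against one in the chosen key step.

Alternative 3: The cut is at ring A's C2–C3 and C5–C6 bonds, back to the aryloxymalonate A7 (derived from 4) and the keto diester A8. In the forward key step, under a methoxide base, one methylene of A8 would be acylated by one ester of A7 and the second methylene by the other ester; enolisation would aromatise the ring to the trihydroxy diester A6.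
- In favour: the ring A C1–O bond, flanked by two oxygens, would be made by ring construction from cheap reagents, with no copper and no oxidation-prone phenol such as 19 in step 8. Two C–C bonds and a ring would form in one step. After debenzylation the ring B C4 oxygen would sit on the hindered carbon as nucleophile, which is the better-matched polarity for the ring B–ring C ether and one the chosen plan cannot use.
- Against: that polarity needs a ring C electrophile at C1, and no simple route to such a pentaoxygenated aryl halide exists, whereas the squarate route gives ring C as a phenol. A6 is still three operations from a usable ring A (ester hydrolysis, double decarboxylation, triple O-methylation) through air-sensitive phloroglucinols. 2-Aryloxymalonates are hindered, poorly electrophilic esters, and the first Claisen adduct can close through oxygen to a pyranone.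
- Comparison: on structure it addresses a terminal ring that can be bought fully oxygenated (19) and leaves ring C open. On mechanism it relies on reversible ionic condensations against an irreversible pericyclic cascade. On step economy it needs about five steps for the ring A–ring B unit against two (steps 7 and 8). It is the equal of the chosen plan in building a polyoxygenated benzene ring with its aryloxy group already in place.

Key step: step 6

Remark: 8 is built by chloride displacement on squaric acid dichloride and not by exchanging a phenol for a methoxy group of a dialkyl squarate, because an aryloxide is the better leaving group and that exchange is uphill.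
Assumption: 16, 19, 23 and 24 are taken as catalogue compounds.

## Route

Step 1
Reactants: 1 syringaldehyde (4-hydroxy-3,5-dimethoxybenzaldehyde)
Product: 2 4-(benzyloxy)-3,5-dimethoxybenzaldehyde
Conditions: BnBr, K2CO3, DMF, 60 °C
Reagents that add atoms: benzyl bromide, BrCc1ccccc1
Why: Williamson ether synthesis on a phenoxide made acidic by the para formyl group; benzyl is chosen because it alone can later be removed by hydrogenolysis beside methyl and ethyl ethers.

Step 2
Reactants: 2 4-(benzyloxy)-3,5-dimethoxybenzaldehyde
Product: 4 4-(benzyloxy)-3,5-dimethoxyphenol, via aryl formate 3 (not isolated)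
Conditions: mCPBA, CH2Cl2, 0 °C to rt; then K2CO3 (cat.), MeOH, rt
Reagents that add atoms: mCPBA (3-chloroperoxybenzoic acid), OOC(=O)c1cccc(Cl)c1
Why: Dakin-type Baeyer–Villiger oxidation; the para benzyloxy group makes the aryl group the migrating group, and formate 3 is methanolysed in the same flask.

Step 3
Reactants: 5 squaric acid (3,4-dihydroxycyclobut-3-ene-1,2-dione)
Product: 6 squaric acid dichloride (3,4-dichlorocyclobut-3-ene-1,2-dione)
Conditions: (COCl)2, DMF (cat.), CH2Cl2, reflux
Reagents that add atoms: oxalyl chloride, ClC(=O)C(Cl)=O
Why: Vilsmeier-type chlorination of a vinylogous carboxylic acid, the standard preparation of this dichloride; the by-products are gases.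

Step 4
Reactants: 6 squaric acid dichloride; 4 4-(benzyloxy)-3,5-dimethoxyphenol
Product: 8 3-[4-(benzyloxy)-3,5-dimethoxyphenoxy]-4-methoxycyclobut-3-ene-1,2-dione, via chloro methoxy squarate 7 (not isolated)
Conditions: MeOH (1.0 equiv), Et2O, 0 °C to rt, then evaporate; 4, Et3N, CH2Cl2, −40 to 0 °C
Reagents that add atoms: methanol, CO
Why: Two successive addition–elimination substitutions at vinylogous acid chloride carbons; the first methoxy group deactivates the remaining C–Cl bond, so one equivalent of methanol should stop at 7. The aryloxide of 4 then displaces chloride irreversibly, and attack at the methoxy-bearing carbon can only revert because aryloxide is the better leaving group.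

Step 5
Reactants: 8 3-[4-(benzyloxy)-3,5-dimethoxyphenoxy]-4-methoxycyclobut-3-ene-1,2-dione; 9 ethyl vinyl ether
Product: 12 rac-2-[4-(benzyloxy)-3,5-dimethoxyphenoxy]-4-(1-ethoxyethenyl)-3,4-dimethoxycyclobut-2-en-1-one, via 1-ethoxyvinyllithium 10 (not isolated), via lithium alkoxide 11 (not isolated)
Conditions: 9, t-BuLi, THF, −78 to 0 °C; add to 8, THF, −78 °C; MeOTf, −78 to −20 °C
Reagents that add atoms: methyl trifluoromethanesulfonate, COS(=O)(=O)C(F)(F)F
Why: Alpha-lithiation of the vinyl ether and 1,2-addition of 10 to the carbonyl next to the methoxy-bearing carbon, which is the vinylogous ester of the weaker aryloxy donor and is flanked by the smaller group, while the other carbonyl is deactivated by the stronger methoxy donor. Alkoxide 11 is O-methylated cold in the flask before it can ring-open; the quaternary centre C4 forms racemic and needs no control because step 6 destroys it.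

Step 6
Reactants: 12 rac-2-[4-(benzyloxy)-3,5-dimethoxyphenoxy]-4-(1-ethoxyethenyl)-3,4-dimethoxycyclobut-2-en-1-one
Product: 15 2-[4-(benzyloxy)-3,5-dimethoxyphenoxy]-5-ethoxy-3,4-dimethoxyphenol, via dienylketene 13 (not isolated), via cyclohexadienone 14 (not isolated)
Conditions: toluene (degassed, 0.02 M), 110 °C
Reagents that add atoms: none
Why: Thermal conrotatory 4π electrocyclic opening of 12 breaks the bond between the carbonyl carbon and the quaternary carbon and gives dienylketene 13; the donor 4-methoxy group turns outward and the 1-ethoxyvinyl group inward, so the ketene carbon and the vinyl CH2 end up cis on the central double bond. Disrotatory 6π electrocyclisation, a six-membered closure in which the ketene C=C serves as one of the three π bonds, then forms the C1–C2 bond of ring C and gives dienone 14, which tautomerises irreversibly to phenol 15. This is the Moore-type ring expansion of squarate-derived 4-alkenyl-4-alkoxycyclobutenones, a known reaction class. The only stereocentre of 12 becomes sp2, so no stereocentre is formed or has to be controlled. The selectivity needed is torquoselectivity (vinyl inward), which the 4-methoxy donor secures; a ketene formed with the vinyl group outward can only revert to 12, since ring opening is reversible and no free hydroxyl is present to trap it as a lactone. The substitution pattern of ring C (aryloxy at C6 beside the new C1 hydroxyl, C2–H between C1 and C3) is already fixed in 12 by the aryloxy group standing alpha to the carbonyl. Degassed solvent and dilution protect the electron-rich ketene and phenol from oxygen and from intermolecular ketene trapping.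

Step 7
Reactants: 16 2-iodo-1,3-dimethoxybenzene
Product: 18 (4-iodo-3,5-dimethoxyphenyl)boronic acid, via pinacol boronate 17 (not isolated)
Conditions: [Ir(OMe)(cod)]2 (cat.), dtbpy (cat.), B2pin2, THF, 80 °C; then NaIO4, NH4OAc, acetone–H2O, rt
Reagents that add atoms: bis(pinacolato)diboron, CC1(C)OB(OC1(C)C)B1OC(C)(C)C(C)(C)O1; water, O
Why: Iridium-catalysed aromatic C–H borylation is sterically governed and should touch only C5–H, the one C–H bond without an ortho substituent, while the C–I bond is tolerated; periodate then cleaves the pinacol ester to the free boronic acid.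

Step 8
Reactants: 18 (4-iodo-3,5-dimethoxyphenyl)boronic acid; 19 2,4,6-trimethoxyphenol
Product: 20 2-iodo-1,3-dimethoxy-5-(2,4,6-trimethoxyphenoxy)benzene
Conditions: Cu(OAc)2, pyridine, 4 Å MS, CH2Cl2, air, rt
Reagents that add atoms: none
Why: Chan–Lam oxidative O-arylation, which accepts phenols with two ortho substituents as long as the boron sits on an unhindered carbon; at room temperature the C–I bond needed for step 9 is not touched.

Step 9
Reactants: 15 2-[4-(benzyloxy)-3,5-dimethoxyphenoxy]-5-ethoxy-3,4-dimethoxyphenol; 20 2-iodo-1,3-dimethoxy-5-(2,4,6-trimethoxyphenoxy)benzene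
Product: 21 1-[4-(benzyloxy)-3,5-dimethoxyphenoxy]-2-[2,6-dimethoxy-4-(2,4,6-trimethoxyphenoxy)phenoxy]-4-ethoxy-5,6-dimethoxybenzene
Conditions: CuI (cat.), picolinic acid (cat.), K3PO4, DMSO, 90 °C, Ar
Reagents that add atoms: none
Why: Ullmann-type copper-catalysed diaryl ether synthesis with a picolinate ligand, a system suited to ortho-substituted partners; the iodide is used for its higher reactivity, its ortho methoxy groups can assist at copper, and 15 offers a single nucleophilic hydroxyl.

Step 10
Reactants: 21 1-[4-(benzyloxy)-3,5-dimethoxyphenoxy]-2-[2,6-dimethoxy-4-(2,4,6-trimethoxyphenoxy)phenoxy]-4-ethoxy-5,6-dimethoxybenzene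
Product: 22 4-{2-[2,6-dimethoxy-4-(2,4,6-trimethoxyphenoxy)phenoxy]-4-ethoxy-5,6-dimethoxyphenoxy}-2,6-dimethoxyphenol
Conditions: H2 (1 atm), Pd/C, EtOAc–MeOH, rt
Reagents that add atoms: none
Why: Hydrogenolysis of the aryl benzyl ether; methyl, ethyl and diaryl ethers are inert and no halogen is left in the molecule.

Step 11
Reactants: 23 4-bromo-2,6-dimethoxyphenol; 24 (3,4,5-trimethoxyphenyl)boronic acid
Product: 25 5-bromo-1,3-dimethoxy-2-(3,4,5-trimethoxyphenoxy)benzene
Conditions: Cu(OAc)2, pyridine, 4 Å MS, CH2Cl2, air, rt
Reagents that add atoms: none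
Why: Chan–Lam O-arylation of a hindered phenol by an unhindered arylboronic acid; the para position of 23 is blocked by bromine against oxidative dimerisation and the C–Br bond survives at room temperature.

Step 12
Reactants: 22 4-{2-[2,6-dimethoxy-4-(2,4,6-trimethoxyphenoxy)phenoxy]-4-ethoxy-5,6-dimethoxyphenoxy}-2,6-dimethoxyphenol; 25 5-bromo-1,3-dimethoxy-2-(3,4,5-trimethoxyphenoxy)benzene
Product: 26 1-{3,5-dimethoxy-4-[3,5-dimethoxy-4-(3,4,5-trimethoxyphenoxy)phenoxy]phenoxy}-2-[2,6-dimethoxy-4-(2,4,6-trimethoxyphenoxy)phenoxy]-4-ethoxy-5,6-dimethoxybenzene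
Conditions: CuI (cat.), picolinic acid (cat.), K3PO4, DMSO, 100 °C, Ar
Reagents that add atoms: none
Why: Ullmann-type coupling in the matched sense, with the hindered phenol as nucleophile and the bromide on an unhindered carbon; an anaerobic method with monovalent copper is preferred over an oxidative coupling because 22 is an easily oxidised para-aryloxyphenol.

Step 13
Reactants: 26 1-{3,5-dimethoxy-4-[3,5-dimethoxy-4-(3,4,5-trimethoxyphenoxy)phenoxy]phenoxy}-2-[2,6-dimethoxy-4-(2,4,6-trimethoxyphenoxy)phenoxy]-4-ethoxy-5,6-dimethoxybenzene
Product: 27 4-{3,5-dihydroxy-4-[3,5-dihydroxy-4-(3,4,5-trihydroxyphenoxy)phenoxy]phenoxy}-5-[2,6-dihydroxy-4-(2,4,6-trihydroxyphenoxy)phenoxy]benzene-1,2,3-triol (CNP0270681.0)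
Conditions: BBr3 (excess), CH2Cl2, −78 °C to rt, Ar; then H2O (degassed), 0 °C
Reagents that add atoms: none
Why: Lewis-acid ether cleavage: BBr3 binds each ether oxygen and bromide attacks the methyl or ethyl carbon, whereas the diaryl ether bonds offer no sp3 carbon and should survive; hydrolysis of the aryl borates under argon releases the fifteen hydroxyls.

## Compound list

1 | syringaldehyde (4-hydroxy-3,5-dimethoxybenzaldehyde) | COc1cc(C=O)cc(OC)c1O | starting material
2 | 4-(benzyloxy)-3,5-dimethoxybenzaldehyde | COc1cc(C=O)cc(OC)c1OCc1ccccc1 | intermediate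
3 | 4-(benzyloxy)-3,5-dimethoxyphenyl formate | O=COc1cc(OC)c(OCc2ccccc2)c(OC)c1 | intermediate (not isolated)
4 | 4-(benzyloxy)-3,5-dimethoxyphenol | COc1cc(O)cc(OC)c1OCc1ccccc1 | intermediate
5 | squaric acid (3,4-dihydroxycyclobut-3-ene-1,2-dione) | OC1=C(O)C(=O)C1=O | starting material
6 | squaric acid dichloride (3,4-dichlorocyclobut-3-ene-1,2-dione) | ClC1=C(Cl)C(=O)C1=O | intermediate
7 | 3-chloro-4-methoxycyclobut-3-ene-1,2-dione | COC1=C(Cl)C(=O)C1=O | intermediate (not isolated)
8 | 3-[4-(benzyloxy)-3,5-dimethoxyphenoxy]-4-methoxycyclobut-3-ene-1,2-dione | COC1=C(Oc2cc(OC)c(OCc3ccccc3)c(OC)c2)C(=O)C1=O | intermediate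
9 | ethyl vinyl ether (ethoxyethene) | C=COCC | starting material
10 | 1-ethoxyvinyllithium | [Li]C(=C)OCC | intermediate (not isolated)
11 | lithium 3-[4-(benzyloxy)-3,5-dimethoxyphenoxy]-1-(1-ethoxyethenyl)-2-methoxy-4-oxocyclobut-2-en-1-olate (racemic) | [Li+].[O-]C1(C(=C)OCC)C(OC)=C(Oc2cc(OC)c(OCc3ccccc3)c(OC)c2)C1=O | intermediate (not isolated)
12 | rac-2-[4-(benzyloxy)-3,5-dimethoxyphenoxy]-4-(1-ethoxyethenyl)-3,4-dimethoxycyclobut-2-en-1-one | C=C(OCC)C1(OC)C(OC)=C(Oc2cc(OC)c(OCc3ccccc3)c(OC)c2)C1=O | intermediate
13 | (3Z)-2-[4-(benzyloxy)-3,5-dimethoxyphenoxy]-5-ethoxy-3,4-dimethoxyhexa-1,3,5-trien-1-one | O=C=C(Oc1cc(OC)c(OCc2ccccc2)c(OC)c1)/C(OC)=C(OC)\C(=C)OCC | intermediate (not isolated)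
14 | 2-[4-(benzyloxy)-3,5-dimethoxyphenoxy]-5-ethoxy-3,4-dimethoxycyclohexa-2,4-dien-1-one | O=C1CC(OCC)=C(OC)C(OC)=C1Oc1cc(OC)c(OCc2ccccc2)c(OC)c1 | intermediate (not isolated)
15 | 2-[4-(benzyloxy)-3,5-dimethoxyphenoxy]-5-ethoxy-3,4-dimethoxyphenol | CCOc1cc(O)c(Oc2cc(OC)c(OCc3ccccc3)c(OC)c2)c(OC)c1OC | intermediate
16 | 2-iodo-1,3-dimethoxybenzene | COc1cccc(OC)c1I | starting material
17 | 2-(4-iodo-3,5-dimethoxyphenyl)-4,4,5,5-tetramethyl-1,3,2-dioxaborolane | COc1cc(B2OC(C)(C)C(C)(C)O2)cc(OC)c1I | intermediate (not isolated)
18 | (4-iodo-3,5-dimethoxyphenyl)boronic acid | COc1cc(B(O)O)cc(OC)c1I | intermediate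
19 | 2,4,6-trimethoxyphenol | COc1cc(OC)c(O)c(OC)c1 | starting material
20 | 2-iodo-1,3-dimethoxy-5-(2,4,6-trimethoxyphenoxy)benzene | COc1cc(OC)c(Oc2cc(OC)c(I)c(OC)c2)c(OC)c1 | intermediate
21 | 1-[4-(benzyloxy)-3,5-dimethoxyphenoxy]-2-[2,6-dimethoxy-4-(2,4,6-trimethoxyphenoxy)phenoxy]-4-ethoxy-5,6-dimethoxybenzene | COc1cc(OC)c(Oc2cc(OC)c(Oc3cc(OCC)c(OC)c(OC)c3Oc3cc(OC)c(OCc4ccccc4)c(OC)c3)c(OC)c2)c(OC)c1 | intermediate
22 | 4-{2-[2,6-dimethoxy-4-(2,4,6-trimethoxyphenoxy)phenoxy]-4-ethoxy-5,6-dimethoxyphenoxy}-2,6-dimethoxyphenol | COc1cc(OC)c(Oc2cc(OC)c(Oc3cc(OCC)c(OC)c(OC)c3Oc3cc(OC)c(O)c(OC)c3)c(OC)c2)c(OC)c1 | intermediate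
23 | 4-bromo-2,6-dimethoxyphenol | COc1cc(Br)cc(OC)c1O | starting material
24 | (3,4,5-trimethoxyphenyl)boronic acid | COc1cc(B(O)O)cc(OC)c1OC | starting material
25 | 5-bromo-1,3-dimethoxy-2-(3,4,5-trimethoxyphenoxy)benzene | COc1cc(Oc2c(OC)cc(Br)cc2OC)cc(OC)c1OC | intermediate
26 | 1-{3,5-dimethoxy-4-[3,5-dimethoxy-4-(3,4,5-trimethoxyphenoxy)phenoxy]phenoxy}-2-[2,6-dimethoxy-4-(2,4,6-trimethoxyphenoxy)phenoxy]-4-ethoxy-5,6-dimethoxybenzene | COc1cc(OC)c(Oc2cc(OC)c(Oc3cc(OCC)c(OC)c(OC)c3Oc3cc(OC)c(Oc4cc(OC)c(Oc5cc(OC)c(OC)c(OC)c5)c(OC)c4)c(OC)c3)c(OC)c2)c(OC)c1 | intermediate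
27 | 4-{3,5-dihydroxy-4-[3,5-dihydroxy-4-(3,4,5-trihydroxyphenoxy)phenoxy]phenoxy}-5-[2,6-dihydroxy-4-(2,4,6-trihydroxyphenoxy)phenoxy]benzene-1,2,3-triol (CNP0270681.0) | Oc1cc(O)c(Oc2cc(O)c(Oc3cc(O)c(O)c(O)c3Oc3cc(O)c(Oc4cc(O)c(Oc5cc(O)c(O)c(O)c5)c(O)c4)c(O)c3)c(O)c2)c(O)c1 | target

## Step count and least certain steps

Total step count: 13. Longest linear sequence: 9 steps (steps 1, 2, 4, 5, 6, 9, 10, 12, 13, from 1 to 27).

Step 6 (key step). What may go wrong: the electrocyclic cascade of the fully O-alkylated cyclobutenone may be slow at temperatures where the electron-rich ketene is lost to intermolecular trapping or oxidation before the 6π closure. Fallback, from 11 back to 15, through the free tertiary alcohol, the substrate type for which this ring expansion is best established: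
- Quenching alkoxide 11 with aqueous NH4Cl at −78 °C in place of methylation should give 2-[4-(benzyloxy)-3,5-dimethoxyphenoxy]-4-(1-ethoxyethenyl)-4-hydroxy-3-methoxycyclobut-2-en-1-one F1.
- Heating F1 in degassed toluene should give the hydroquinone 2-[4-(benzyloxy)-3,5-dimethoxyphenoxy]-5-ethoxy-3-methoxybenzene-1,4-diol F2.
- The two hydroxyls of F2 differ in hindrance (C1–OH has an ortho hydrogen, C4–OH lies between ethoxy and methoxy), so pivaloyl chloride and pyridine at low temperature should acylate C1–OH to give 2-[4-(benzyloxy)-3,5-dimethoxyphenoxy]-5-ethoxy-4-hydroxy-3-methoxyphenyl 2,2-dimethylpropanoate F3.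
- MeI and K2CO3 in acetone then methylate the remaining hydroxyl to give 2-[4-(benzyloxy)-3,5-dimethoxyphenoxy]-5-ethoxy-3,4-dimethoxyphenyl 2,2-dimethylpropanoate F4, and K2CO3 in MeOH removes the pivaloyl group to return to 15.

Step 5. What may go wrong: addition to the other carbonyl, or addition–elimination with loss of the aryloxide, because the two carbonyls of 8 differ only in the donor strength of aryloxy against methoxy. Fallback, from 6 to 12, through a symmetrical squarate in which the two carbonyls are equivalent:
- Two equivalents of 4 with Et3N and 6 should give 3,4-bis[4-(benzyloxy)-3,5-dimethoxyphenoxy]cyclobut-3-ene-1,2-dione F5.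
- Addition of 10 and capture with MeOTf as in step 5 can then give only one constitution, 2,3-bis[4-(benzyloxy)-3,5-dimethoxyphenoxy]-4-(1-ethoxyethenyl)-4-methoxycyclobut-2-en-1-one F6.
- In F6 only C3, the beta carbon of the vinylogous ester, is open to addition–elimination, so one equivalent of NaOMe in MeOH–THF at −20 °C should replace that aryloxy group by methoxy and give 12, with release of 4 for recovery.

Step 9. What may go wrong: slow reaction at the iodide between two methoxy groups with a phenol that itself carries an ortho aryloxy group, so that protodeiodination of 20 outruns C–O bond formation. Fallback, from 15 to 21, with ring B brought in as a smaller, activated electrophile and ring A added afterwards: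
- Commercial 4-bromo-3,5-dimethoxybenzaldehyde, whose para formyl group activates the C–Br bond, is coupled with 15 (CuI, picolinic acid, K3PO4, DMSO) to give 4-{2-[4-(benzyloxy)-3,5-dimethoxyphenoxy]-5-ethoxy-3,4-dimethoxyphenoxy}-3,5-dimethoxybenzaldehyde F7.
- Dakin oxidation (mCPBA, then K2CO3 in MeOH) turns the formyl group into the ring B C1 hydroxyl and gives 4-{2-[4-(benzyloxy)-3,5-dimethoxyphenoxy]-5-ethoxy-3,4-dimethoxyphenoxy}-3,5-dimethoxyphenol F8.
- This unhindered phenol is arylated with commercial 2-iodo-1,3,5-trimethoxybenzene under the same copper conditions to give 21.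

Step 12. What may go wrong: oxidative degradation of the electron-rich phenol 22 under hot basic conditions faster than its coupling with the electron-rich bromide. Fallback, from 25 to 26, by metal-free aryl transfer from trivalent iodine at room temperature:
- Bromine–lithium exchange on 25 (n-BuLi, THF, −78 °C) followed by I2 gives 5-iodo-1,3-dimethoxy-2-(3,4,5-trimethoxyphenoxy)benzene F9.
- Oxidation with mCPBA and TsOH and then addition of 1,3,5-trimethoxybenzene gives [3,5-dimethoxy-4-(3,4,5-trimethoxyphenoxy)phenyl](2,4,6-trimethoxyphenyl)iodonium 4-methylbenzenesulfonate F10.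
- The potassium phenoxide of 22 (t-BuOK, toluene–THF, rt) should take the less electron-rich, unhindered ring E aryl group by ligand coupling and give 26, the trimethoxyphenyl group leaving as its iodide.

Step 13. What may go wrong: incomplete cleavage of the last ethers, since boron chelates of the trioxygenated rings slow the final dealkylations, together with air oxidation of the free polyphenol during aqueous isolation. Fallback, from 26 to 27, in which the polyphenol is never isolated free from the crude mixture:
- After the BBr3 treatment and a methanol quench, the volatiles are removed and the residue is acetylated (Ac2O, pyridine, DMAP) to the pentadecaacetate of 27, 4-{3,5-diacetoxy-4-[3,5-diacetoxy-4-(3,4,5-triacetoxyphenoxy)phenoxy]phenoxy}-5-[2,6-diacetoxy-4-(2,4,6-triacetoxyphenoxy)phenoxy]benzene-1,2,3-triyl triacetate F11.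
- F11 is air-stable and can be purified by chromatography, with partly alkylated acetates separated and resubmitted.
- Acid methanolysis (HCl in degassed MeOH, rt) then releases 27 under non-oxidising conditions.

## Further compounds

F1 | step 6 | 2-[4-(benzyloxy)-3,5-dimethoxyphenoxy]-4-(1-ethoxyethenyl)-4-hydroxy-3-methoxycyclobut-2-en-1-one (racemic) | C=C(OCC)C1(O)C(OC)=C(Oc2cc(OC)c(OCc3ccccc3)c(OC)c2)C1=O
F2 | step 6 | 2-[4-(benzyloxy)-3,5-dimethoxyphenoxy]-5-ethoxy-3-methoxybenzene-1,4-diol | CCOc1cc(O)c(Oc2cc(OC)c(OCc3ccccc3)c(OC)c2)c(OC)c1O
F3 | step 6 | 2-[4-(benzyloxy)-3,5-dimethoxyphenoxy]-5-ethoxy-4-hydroxy-3-methoxyphenyl 2,2-dimethylpropanoate | CCOc1cc(OC(=O)C(C)(C)C)c(Oc2cc(OC)c(OCc3ccccc3)c(OC)c2)c(OC)c1O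
F4 | step 6 | 2-[4-(benzyloxy)-3,5-dimethoxyphenoxy]-5-ethoxy-3,4-dimethoxyphenyl 2,2-dimethylpropanoate | CCOc1cc(OC(=O)C(C)(C)C)c(Oc2cc(OC)c(OCc3ccccc3)c(OC)c2)c(OC)c1OC
F5 | step 5 | 3,4-bis[4-(benzyloxy)-3,5-dimethoxyphenoxy]cyclobut-3-ene-1,2-dione | O=C1C(=O)C(Oc2cc(OC)c(OCc3ccccc3)c(OC)c2)=C1Oc1cc(OC)c(OCc2ccccc2)c(OC)c1
F6 | step 5 | 2,3-bis[4-(benzyloxy)-3,5-dimethoxyphenoxy]-4-(1-ethoxyethenyl)-4-methoxycyclobut-2-en-1-one (racemic) | C=C(OCC)C1(OC)C(Oc2cc(OC)c(OCc3ccccc3)c(OC)c2)=C(Oc2cc(OC)c(OCc3ccccc3)c(OC)c2)C1=O
F7 | step 9 | 4-{2-[4-(benzyloxy)-3,5-dimethoxyphenoxy]-5-ethoxy-3,4-dimethoxyphenoxy}-3,5-dimethoxybenzaldehyde | CCOc1cc(Oc2c(OC)cc(C=O)cc2OC)c(Oc2cc(OC)c(OCc3ccccc3)c(OC)c2)c(OC)c1OC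
F8 | step 9 | 4-{2-[4-(benzyloxy)-3,5-dimethoxyphenoxy]-5-ethoxy-3,4-dimethoxyphenoxy}-3,5-dimethoxyphenol | CCOc1cc(Oc2c(OC)cc(O)cc2OC)c(Oc2cc(OC)c(OCc3ccccc3)c(OC)c2)c(OC)c1OC
F9 | step 12 | 5-iodo-1,3-dimethoxy-2-(3,4,5-trimethoxyphenoxy)benzene | COc1cc(Oc2c(OC)cc(I)cc2OC)cc(OC)c1OC
F10 | step 12 | [3,5-dimethoxy-4-(3,4,5-trimethoxyphenoxy)phenyl](2,4,6-trimethoxyphenyl)iodonium 4-methylbenzenesulfonate | COc1cc(OC)c([I+]c2cc(OC)c(Oc3cc(OC)c(OC)c(OC)c3)c(OC)c2)c(OC)c1.Cc1ccc(S(=O)(=O)[O-])cc1
F11 | step 13 | pentadecaacetate of 27: 4-{3,5-diacetoxy-4-[3,5-diacetoxy-4-(3,4,5-triacetoxyphenoxy)phenoxy]phenoxy}-5-[2,6-diacetoxy-4-(2,4,6-triacetoxyphenoxy)phenoxy]benzene-1,2,3-triyl triacetate | CC(=O)Oc1cc(OC(C)=O)c(Oc2cc(OC(C)=O)c(Oc3cc(OC(C)=O)c(OC(C)=O)c(OC(C)=O)c3Oc3cc(OC(C)=O)c(Oc4cc(OC(C)=O)c(Oc5cc(OC(C)=O)c(OC(C)=O)c(OC(C)=O)c5)c(OC(C)=O)c4)c(OC(C)=O)c3)c(OC(C)=O)c2)c(OC(C)=O)c1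
A1 | alternative 1 | dodeca-O-methyl ether of the target with free hydroxyls at ring A C4, ring C C4 and ring F C4 | Oc1cc(OC)c(Oc2cc(OC)c(Oc3cc(OC)c(O)c(OC)c3Oc3cc(OC)c(Oc4cc(OC)c(Oc5cc(OC)c(O)c(OC)c5)c(OC)c4)c(OC)c3)c(OC)c2)c(OC)c1
A2 | alternative 1 | dodeca-O-methyl hexaaryl ether with formyl groups at ring A C4, ring C C4 and ring F C4 | O=Cc1cc(OC)c(Oc2cc(OC)c(Oc3cc(OC)c(C=O)c(OC)c3Oc3cc(OC)c(Oc4cc(OC)c(Oc5cc(OC)c(C=O)c(OC)c5)c(OC)c4)c(OC)c3)c(OC)c2)c(OC)c1
A3 | alternative 2 | 5-[4-(benzyloxy)-2,6-dimethoxyphenoxy]-2-[(tert-butyldimethylsilyl)oxy]-3-methoxyphenol | COc1cc(Oc2c(OC)cc(OCc3ccccc3)cc2OC)cc(O)c1O[Si](C)(C)C(C)(C)C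
A4 | alternative 2 | 5-(benzyloxy)-2-(ethynyloxy)-1,3-dimethoxybenzene | C#COc1c(OC)cc(OCc2ccccc2)cc1OC
A5 | alternative 2 | 4-[(tert-butyldimethylsilyl)oxy]-3-methoxycyclobut-2-en-1-one (racemic) | COC1=CC(=O)C1O[Si](C)(C)C(C)(C)C
A6 | alternative 3 | dimethyl 5-[4-(benzyloxy)-3,5-dimethoxyphenoxy]-2,4,6-trihydroxybenzene-1,3-dicarboxylate | COC(=O)c1c(O)c(C(=O)OC)c(O)c(Oc2cc(OC)c(OCc3ccccc3)c(OC)c2)c1O
A7 | alternative 3 | dimethyl 2-[4-(benzyloxy)-3,5-dimethoxyphenoxy]propanedioate | COC(=O)C(Oc1cc(OC)c(OCc2ccccc2)c(OC)c1)C(=O)OC
A8 | alternative 3 | dimethyl 3-oxopentanedioate | COC(=O)CC(=O)CC(=O)OC
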